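The C9–C10 bond is formed last, closing ring B onto a finished ring A. The vicinal pair O-1/quaternary C-10 is read as a C1–C10 epoxide. Cp2TiCl (trivalent titanium) opens the cis-epoxide of an α-cyclogeranyl precursor to the tertiary C-10 radical, which adds 6-endo to C-9 of a pendant butenolide; the titanium enolate then expels a C-7 acetate. One operation should give 1β-hydroxycinnamolide: ring B, C-9, C-10, the free 1β-hydroxyl and the C7=C8 enoate. The precursor is built from 2,4,4-trimethylcyclohexenone by CBS reduction, Claisen rearrangement and addition of a butenolide α-anion. Esterification, lactone reduction and Swern oxidation finish.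

Key step: step 8

Remarks on the chemistry: positions carry drimane numbers throughout, also in monocyclic compounds (C-1 carbinol, C-5/C-10 ring fusion, C-11 on C-9, C-12 on C-8). Compounds 1 and 5 are taken as purchasable. The carbinol centre C-7 in 8–11 is carried as an epimer mixture because step 8 destroys it.

Step 1
Reactants: 1 2,4,4-trimethylcyclohex-2-en-1-one
Product: 2 (R)-2,4,4-trimethylcyclohex-2-en-1-ol
Conditions: (S)-Me-CBS oxazaborolidine (10 mol %), BH3·SMe2, THF, −20 °C; MeOH quench
Reagents that add atoms: none
Why: Corey–Bakshi–Shibata reduction, in which the 2-methylalkenyl arm acts as the large group, so the (S)-catalyst should deliver hydride to the face that gives the (R)-allylic alcohol (this sets the O-1 centre, later relayed to C-5).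

Step 2
Reactants: 2 (R)-2,4,4-trimethylcyclohex-2-en-1-ol
Product: 3 ethyl 2-[(1S)-2,6,6-trimethylcyclohex-2-en-1-yl]acetate
Conditions: triethyl orthoacetate (excess), propionic acid (cat.), 140 °C, ethanol distilled off
Reagents that add atoms: triethyl orthoacetate CC(OCC)(OCC)OCC
Why: Johnson–Claisen [3,3] rearrangement is suprafacial across the ring, so the new C5–C6 bond forms on the face the C–O bond leaves, setting C-5 as (S) and moving the alkene to C10=C1.

Step 3
Reactants: 3 ethyl 2-[(1S)-2,6,6-trimethylcyclohex-2-en-1-yl]acetate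
Product: 4 2-[(1S)-2,6,6-trimethylcyclohex-2-en-1-yl]acetaldehyde
Conditions: i-Bu2AlH (DIBAL-H, 1.05 equiv), CH2Cl2, −78 °C; Rochelle salt work-up
Reagents that add atoms: none
Why: partial ester reduction stops at the aldehyde because the tetrahedral aluminium hemiacetal is stable at −78 °C.

Step 4
Reactants: 5 3-bromofuran-2(5H)-one
Product: 6 3-bromo-2-(triisopropylsilyloxy)furan
Conditions: i-Pr3SiOTf, Et3N, CH2Cl2, 0 °C
Reagents that add atoms: triisopropylsilyl trifluoromethanesulfonate CC(C)[Si](OS(=O)(=O)C(F)(F)F)(C(C)C)C(C)C
Why: soft enolisation and O-silylation of the butenolide gives the aromatic 2-silyloxyfuran (silyl dienol ether formation).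

Step 5
Reactants: 6 3-bromo-2-(triisopropylsilyloxy)furan; 4 2-[(1S)-2,6,6-trimethylcyclohex-2-en-1-yl]acetaldehyde
Product: 9 3-{1-hydroxy-2-[(1S)-2,6,6-trimethylcyclohex-2-en-1-yl]ethyl}furan-2(5H)-one (carbinol epimers), via 3-lithio-2-(triisopropylsilyloxy)furan 7 (not isolated), via silyloxyfuran carbinol 8 (not isolated)
Conditions: n-BuLi, THF, −78 °C; then 4, −78 °C; then 1 M HCl, THF, 0 °C
Reagents that add atoms: none
Why: bromine–lithium exchange gives a butenolide α-anion equivalent that adds 1,2 to the aldehyde, and acid hydrolysis of the silyl ketene acetal with γ-protonation returns the conjugated butenolide; the new carbinol centre is uncontrolled and irrelevant.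

Step 6
Reactants: 9 hydroxybutenolide
Product: 10 1-(2-oxo-2,5-dihydrofuran-3-yl)-2-[(1S)-2,6,6-trimethylcyclohex-2-en-1-yl]ethyl acetate (carbinol epimers)
Conditions: Ac2O, pyridine, CH2Cl2, 0 °C to rt
Reagents that add atoms: acetic anhydride CC(=O)OC(C)=O
Why: simple O-acylation turns the C-7 hydroxyl into the leaving group needed in step 8, with pyridine alone used to avoid allylic transposition of the Baylis–Hillman-type acetate.

Step 7
Reactants: 10 acetate
Product: 11 cis-epoxy acetate: the C1–C10 oxirane of 10, oxygen on the ring face that carries the C-5 side chain (C-7 epimers)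
Conditions: mCPBA, NaHCO3, CH2Cl2, 0 °C
Reagents that add atoms: 3-chloroperbenzoic acid OOC(=O)c1cccc(Cl)c1
Why: Prilezhaev epoxidation attacks only the electron-rich trisubstituted ring alkene (the butenolide is electron-poor), and should come from the face syn to the pseudoaxial side chain and anti to the axial C-4 methyl, as is usual for α-ionone-type rings; this sets O-1 as β.

Step 8
Reactants: 11 cis-epoxy acetate
Product: 12 1β-hydroxycinnamolide (1β-hydroxydrim-7-en-12,11-olide; 5α-H, 9α-H, 10β-CH3, lactone C=O at C-12 on C-8, OCH2 = C-11 on C-9)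
Conditions: Cp2TiCl2 (2.5 equiv), Zn dust, THF, rt, to give green Cp2TiCl; 11 added slowly (final 0.01 M); 1 M HCl work-up
Reagents that add atoms: none
Why: Cp2TiCl transfers one electron to the oxirane, which opens at the more substituted carbon to the tertiary C-10 radical with O-1 bound to titanium (Nugent–RajanBabu reductive epoxide opening); the radical adds to C-9, the β-carbon of the butenolide, a second Cp2TiCl reduces the α-lactone radical to a titanium enolate, and E1cB loss of the C-7 acetate gives the C7=C8 alkene, as in radical additions to Morita–Baylis–Hillman acetates. The closest known reaction type is the titanocene-mediated epoxide/enoate radical cyclisation, with the second ring closure of epoxypolyprene cyclisations as the direct model. Ring B closes 6-endo-trig, since 5-exo attack at the fully substituted C-8 would give an unstabilised radical. At C-10, O-1 (as its titanium alkoxide) and the C-5 side chain are cis-1,3 and both equatorial on the ring A chair, so the planar radical should be attacked from the α face through a chair-like transition state that gives the trans-decalin with the C-10 methyl axial β, whereas β attack would place the new bond syn-axial to the axial C-4 methyl. At C-9, the lactone ring holds C-11 trans to C-7 across C8=C9, which places C-11 equatorial (9β, 9α-H) in that chair. The step needs cyclisation to outrun reduction of the tertiary radical and elimination to outrun protonation of the enolate; slow addition to excess Cp2TiCl without a proton source should secure both, because the bulky titanocene traps tertiary radicals slowly.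

Step 9
Reactants: 12 1β-hydroxycinnamolide; 13 (E)-4-methoxycinnamic acid
Product: 14 1β-[(E)-4-methoxycinnamoyloxy]cinnamolide
Conditions: DCC, DMAP (1 equiv), CH2Cl2, rt to 40 °C
Reagents that add atoms: none
Why: Steglich esterification acylates the hindered equatorial 1β-hydroxyl through the acylpyridinium without touching C-9 or the alkene geometry.

Step 10
Reactants: 14 1β-[(E)-4-methoxycinnamoyloxy]cinnamolide
Product: 16 1β-[(E)-4-methoxycinnamoyloxy]drim-7-ene-11,12-diol, via lactol 15 (not isolated)
Conditions: i-Bu2AlH (1.2 equiv, slow addition), CH2Cl2, −78 °C; MeOH quench; then NaBH4, CeCl3·7H2O, MeOH, 0 °C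
Reagents that add atoms: none
Why: the s-cis lactone is more electrophilic than the donor-conjugated, sterically screened 4-methoxycinnamate, so DIBAL-H should stop at the lactol, whose open hydroxy-enal form is reduced 1,2 under Luche conditions that leave esters alone.

Step 11
Reactants: 16 1β-[(E)-4-methoxycinnamoyloxy]drim-7-ene-11,12-diol
Product: 17 1β-[(E)-4-methoxycinnamoyloxy]polygodial, the target (1R,5S,9R,10S)
Conditions: (COCl)2, DMSO, CH2Cl2, −78 °C; Et3N, −78 to −40 °C; cold pH 7 buffer work-up
Reagents that add atoms: none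
Why: Swern oxidation activates both primary alcohols before base is added, so the dialdehyde should form without lactol formation, and the cold, brief exposure to amine keeps the epimerisable C-9 (β-CHO) intact.

Compound list
1 | 2,4,4-trimethylcyclohex-2-en-1-one | CC1=CC(C)(C)CCC1=O | starting material
2 | (R)-2,4,4-trimethylcyclohex-2-en-1-ol | CC1=CC(C)(C)CC[C@H]1O | intermediate
3 | ethyl 2-[(1S)-2,6,6-trimethylcyclohex-2-en-1-yl]acetate | CCOC(=O)C[C@@H]1C(C)=CCCC1(C)C | intermediate
4 | 2-[(1S)-2,6,6-trimethylcyclohex-2-en-1-yl]acetaldehyde | O=CC[C@@H]1C(C)=CCCC1(C)C | intermediate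
5 | 3-bromofuran-2(5H)-one | O=C1OCC=C1Br | starting material
6 | 3-bromo-2-(triisopropylsilyloxy)furan | CC(C)[Si](Oc1occc1Br)(C(C)C)C(C)C | intermediate
7 | 3-lithio-2-(triisopropylsilyloxy)furan | [Li]c1ccoc1O[Si](C(C)C)(C(C)C)C(C)C | intermediate (not isolated)
8 | 1-[2-(triisopropylsilyloxy)furan-3-yl]-2-[(1S)-2,6,6-trimethylcyclohex-2-en-1-yl]ethan-1-ol, carbinol epimers | OC(C[C@@H]1C(C)=CCCC1(C)C)c1ccoc1O[Si](C(C)C)(C(C)C)C(C)C | intermediate (not isolated)
9 | 3-{1-hydroxy-2-[(1S)-2,6,6-trimethylcyclohex-2-en-1-yl]ethyl}furan-2(5H)-one, carbinol epimers | O=C1OCC=C1C(O)C[C@@H]1C(C)=CCCC1(C)C | intermediate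
10 | 1-(2-oxo-2,5-dihydrofuran-3-yl)-2-[(1S)-2,6,6-trimethylcyclohex-2-en-1-yl]ethyl acetate, carbinol epimers | CC(=O)OC(C[C@@H]1C(C)=CCCC1(C)C)C1=CCOC1=O | intermediate
11 | cis-epoxy acetate: 1-(2-oxo-2,5-dihydrofuran-3-yl)-2-(1,3,3-trimethyl-7-oxabicyclo[4.1.0]heptan-2-yl)ethyl acetate, oxirane oxygen cis to the side chain, C-7 epimers | CC(=O)OC(C[C@@H]1[C@]2(C)O[C@@H]2CCC1(C)C)C1=CCOC1=O | intermediate
12 | 1β-hydroxycinnamolide (1β-hydroxydrim-7-en-12,11-olide) | O[C@@H]1CCC(C)(C)[C@@H]2CC=C3C(=O)OC[C@@H]3[C@@]12C | intermediate
13 | (E)-4-methoxycinnamic acid | COc1ccc(/C=C/C(=O)O)cc1 | starting material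
14 | 1β-[(E)-4-methoxycinnamoyloxy]cinnamolide | COc1ccc(/C=C/C(=O)O[C@@H]2CCC(C)(C)[C@@H]3CC=C4C(=O)OC[C@@H]4[C@@]23C)cc1 | intermediate
15 | lactol of 14 (12-hydroxy-11,12-epoxy, anomer mixture) | COc1ccc(/C=C/C(=O)O[C@@H]2CCC(C)(C)[C@@H]3CC=C4C(O)OC[C@@H]4[C@@]23C)cc1 | intermediate (not isolated)
16 | 1β-[(E)-4-methoxycinnamoyloxy]drim-7-ene-11,12-diol | COc1ccc(/C=C/C(=O)O[C@@H]2CCC(C)(C)[C@@H]3CC=C(CO)[C@H](CO)[C@@]23C)cc1 | intermediate
17 | 1β-[(E)-4-methoxycinnamoyloxy]polygodial | COc1ccc(/C=C/C(=O)O[C@@H]2CCC(C)(C)[C@@H]3CC=C(C=O)[C@H](C=O)[C@@]23C)cc1 | target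

Total step count: 11. Longest linear sequence: 10 steps (steps 1–3 and 5–11, from 1 to 17).

Steps most likely to fail

Step 8. The tertiary β-titanoxy radical may be reduced a second time and lose the oxygen, or the oxirane may rearrange on the Lewis-acidic titanium, before ring closure; the enolate may also be protonated before acetate leaves. The fallback sets out from 11 and separates radical generation, cyclisation and alkene formation. Aqueous HBr (48 %) in CHCl3 at 0 °C should open the oxirane at the tertiary carbon to the tertiary bromohydrin F1 (C-10 bromide, 1β-hydroxyl retained). Bu3SnH with AIBN in benzene at 80 °C under syringe-pump addition should generate the same C-10 radical, which cyclises 6-endo onto the butenolide and is quenched by hydrogen transfer to give 7-acetoxy-1β-hydroxydriman-12,11-olide F2. DBU in toluene at rt then eliminates acetic acid by E1cB towards C-7 and returns to the route at 12.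

Step 7. Facial selectivity of the peracid may be poor, and the trans-epoxide would end as the 1α-alcohol. The fallback sets out from 9 and uses the free C-7 hydroxyl as a directing group. VO(acac)2 (cat.) with t-BuOOH in CH2Cl2 at rt should deliver oxygen only to the ring face that carries the side chain, giving the cis-epoxy alcohol F3. Acetylation (Ac2O, pyridine) returns to the route at 11.

Step 10. The aluminium hydride may also attack or cleave the cinnamate, or over-reduce. The fallback sets out from 12 and reduces before the ester is present. LiAlH4 in THF at 0 °C gives drim-7-ene-1β,11,12-triol F4. TBSCl (2.1 equiv) with imidazole in DMF at 0 °C should silylate only the two primary hydroxyls, giving the 11,12-bis-silyl ether F5. Steglich esterification with 13 (DCC, DMAP) gives the 1β-cinnamate bis-silyl ether F6. HF·pyridine in THF removes both silyl groups and returns to the route at 16.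

Further compounds
F1 | step 8 | tertiary bromohydrin from 11 (C-10 bromide α, 1β-hydroxyl, C-7 epimers) | CC(=O)OC(C[C@@H]1[C@@](C)(Br)[C@H](O)CCC1(C)C)C1=CCOC1=O
F2 | step 8 | 7-acetoxy-1β-hydroxydriman-12,11-olide (C-7/C-8 epimers) | O[C@@H]1CCC(C)(C)[C@@H]2CC(OC(C)=O)C3C(=O)OC[C@@H]3[C@@]12C
F3 | step 7 | cis-epoxy alcohol: C1–C10 oxirane of 9, oxygen cis to the side chain (C-7 epimers) | O=C1OCC=C1C(O)C[C@@H]1[C@]2(C)O[C@@H]2CCC1(C)C
F4 | step 10 | drim-7-ene-1β,11,12-triol | O[C@@H]1CCC(C)(C)[C@@H]2CC=C(CO)[C@H](CO)[C@@]12C
F5 | step 10 | 11,12-bis(tert-butyldimethylsilyloxy)drim-7-en-1β-ol | O[C@@H]1CCC(C)(C)[C@@H]2CC=C(CO[Si](C)(C)C(C)(C)C)[C@H](CO[Si](C)(C)C(C)(C)C)[C@@]12C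
F6 | step 10 | 1β-[(E)-4-methoxycinnamoyloxy]-11,12-bis(tert-butyldimethylsilyloxy)drim-7-ene | COc1ccc(/C=C/C(=O)O[C@@H]2CCC(C)(C)[C@@H]3CC=C(CO[Si](C)(C)C(C)(C)C)[C@H](CO[Si](C)(C)C(C)(C)C)[C@@]23C)cc1
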